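(The runs stem from a simulated flask for substances that don't exist.)

**Pitfall.** A rate law read from these runs seems to hold a substrate factor, yet green, teal and amber each start at 0.10 M of substrate, so their charges do not test that factor.

all flasks: substrate 0.10 M
- green: coupling partner 0.055 M; initiator 1.6 mM; temperature 20 °C; run made earlier
- teal: coupling partner 0.083 M; initiator 1.6 mM; temperature 35 °C; run made earlier
- amber: coupling partner 0.11 M; initiator 3.2 mM; temperature 20 °C; run made earlier
- eta: coupling partner 0.110 M; initiator 1.6 mM; at 25 °C until 2.0 min, from then on at 45 °C; time 10 min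
- delta: coupling partner 0.110 M; initiator 1.6 mM; at 25 °C throughout; time 10 min

- green (time / min: product / %, substrate / %): 1.33: 1.1, 99.7; 2.50: 4.9, 97.5; 4.00: 5.8, 94.2; 5.00: 7.3, 93.5; 6.00: 8.6, 91.9
- teal (time / min: product / %, substrate / %): 0.833: 7.9, 92.9; 1.50: 12.8, 87.8; 2.50: 19.0, 84.0; 3.00: 23.1, 76.9; 4.00: 26.0, 72.7
- amber (time / min: product / %, substrate / %): 0.500: 2.8, 95.6; 1.50: 4.8, 94.4; 3.00: 12.8, 88.9; 4.00: 15.2, 86.7; 6.00: 23.1, 78.0

(scatter of a reading: 1 percentage point)

* the winner by amount of product, in percent of the substrate charged; "neither" if no more than 2 percentage points parts them (eta / delta / neither)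
* how much product is there at the end, in percent of the substrate charged: eta
* how much product is there at the end, in percent of the substrate charged: delta

- a reading or a percentage of product counts all its forms, free or not

**Partner constant.** Green's last reading gives 0.0283 min⁻¹ for the partner constant, the rate of product divided by the coupling partner present (a pseudo-first-order constant). Amber, with twice the partner and twice the initiator, reads 0.0393 min⁻¹, and dividing by the square root of the initiator ratio returns 0.0278 min⁻¹. Teal reads 0.0939 min⁻¹ at 35 °C, which makes an apparent activation energy of 60.0 kJ mol⁻¹.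

**The clock.** The constant then stands at 0.0428 min⁻¹ at 25 °C and 0.196 min⁻¹ at 45 °C. Constant times minutes gives a clock: 0.428 for delta and 1.65 for eta. The partner left is e to the minus clock, and the partner gone is product. That reckoning gives 89.0 % for eta and 38.3 % for delta, so it backs your hunch that eta wins: eta comes out ahead of delta by 51 percentage points, well beyond the margin. With 0.110 M of coupling partner against 0.10 M of substrate, substrate is the limiting reagent, and this reckoning carries no substrate factor.

**The flasks.** The forecast names eta, with 65 % for eta and 34 % for delta, and shades eta for “initiator decay or product inhibition”, which leaves it below this reckoning. Eta gives 86.5 % and delta 37.1 %.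

    initiator → 2 initiating radical (k = 1.10 × 10⁻⁴ s⁻¹, Ea = 105 kJ mol⁻¹)
    substrate + initiating radical → capped initiator + first chain carrier (k = 7.00 × 10⁵ M⁻¹ s⁻¹, Ea = 23.0 kJ mol⁻¹)
    coupling partner + first chain carrier ⇌ product + second chain carrier (K = 40.0, k = 41000 M⁻¹ s⁻¹, Ea = 20.0 kJ mol⁻¹, ΔH = −45.0 kJ mol⁻¹)
    substrate + second chain carrier → by-product + first chain carrier (k = 66000 M⁻¹ s⁻¹, Ea = 24.0 kJ mol⁻¹)
    2 second chain carrier → ended chains A (k = 8.10 × 10⁶ M⁻¹ s⁻¹, Ea = 9.00 kJ mol⁻¹)
    2 first chain carrier → ended chains B (k = 6.00 × 10⁸ M⁻¹ s⁻¹, Ea = 8.00 kJ mol⁻¹)
    crystals ⇌ product, rate k7*(cs7 - [product]) while solid is left; crystals form when [product] > cs7 (solubility = 50.0 mM, k = 0.00710 s⁻¹)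
    (constants at 25 °C)

**Partner check.** In delta at 4.44 min the coupling partner has a half-life of 17 min by the forward rate of its step with first chain carrier alone, and the partner constant gives 16.2 min. The initiator's half-life in delta by its own step at that time is 110 min, longer, and at the end of delta 94 % of the charged initiator is left against 66 % of the charged partner. Eta ends 2.5 points below its clock. At 40 °C the constant is 0.137 min⁻¹, and its clock reads 81.9 %; the flask like delta kept there holds 81.1 %.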